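**Retrosynthetic overview**
1. Target ⇒ selective O-acetylation of the C4 CH2OH ⇒ Mitsunobu etherification of a decalin triol with umbelliferone at C11.
2. Triol ⇒ LiAlH4 reduction of a C3-keto/C4-ester/C11-acetate decalin (chiral auxiliary released) ⇒ C4 methylation of a bicyclic β-keto ester.
3. Key disconnection C4–C5 (then C10–C9): Mn(OAc)3 turns the nucleophilic α-carbon of a β-keto ester into an electrophilic α-radical (enolonium equivalent) that attacks the nucleophilic C5=C10 alkene. Ring A closes first, ring B second, and Cu(OAc)2 ends the cascade as the C8 methylidene; a Yb(OTf)3-chelated (−)-8-phenylmenthyl ester fixes the absolute sense.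
4. Acyclic keto ester ⇒ γ-alkylation of the auxiliary acetoacetate dianion with (2E,6E)-8-bromogeranyl acetate ⇒ geranyl acetate (SeO2 oxidation, Appel) and (−)-8-phenylmenthol plus the diketene–acetone adduct.

Assumption: drimane numbering is used for the decalin (C3 carbinol, C4 quaternary carbon, C5/C10 ring fusion, C8 methylidene carbon, C9 bearing C11H2O); (−)-8-phenylmenthol is bought and recovered in step 7.

**Step 1**
Reactants: 1 (−)-8-phenylmenthol [(1R,2S,5R)-5-methyl-2-(2-phenylpropan-2-yl)cyclohexan-1-ol]; 2 2,2,6-trimethyl-4H-1,3-dioxin-4-one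
Product: 4 (−)-8-phenylmenthyl acetoacetate [(1R,2S,5R)-5-methyl-2-(2-phenylpropan-2-yl)cyclohexyl 3-oxobutanoate], via acetylketene 3 (not isolated)
Conditions: xylenes, 140 °C, 1 h (acetone distilled off)
Reagents that add atoms: none
Why: Thermal retro-[4+2] of the dioxinone releases acetylketene, which the hindered secondary alcohol traps cleanly (acetoacetylation via an acylketene) without touching the three auxiliary stereocentres.

**Step 2**
Reactants: 5 geranyl acetate [(2E)-3,7-dimethylocta-2,6-dien-1-yl acetate]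
Product: 6 (2E,6E)-8-hydroxy-3,7-dimethylocta-2,6-dien-1-yl acetate
Conditions: SeO2 (0.3 equiv), t-BuOOH (3 equiv), salicylic acid (0.1 equiv), CH2Cl2, 0 °C → rt
Reagents that add atoms: tert-butyl hydroperoxide, CC(C)(C)OO
Why: Catalytic SeO2 allylic oxidation (ene reaction then [2,3]-sigmatropic shift) selects the (E)-methyl group of the electron-richer distal alkene, so the new CH2OH is trans to the chain and the 6E geometry needed for a trans ring fusion is in place.

**Step 3**
Reactants: 6 (2E,6E)-8-hydroxy-3,7-dimethylocta-2,6-dien-1-yl acetate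
Product: 7 (2E,6E)-8-bromo-3,7-dimethylocta-2,6-dien-1-yl acetate
Conditions: CBr4, PPh3, CH2Cl2, 0 °C
Reagents that add atoms: tetrabromomethane, BrC(Br)(Br)Br
Why: Appel reaction, in which bromide displaces the alkoxyphosphonium of the primary allylic alcohol by SN2 under neutral conditions that keep the acetate and both E alkenes intact.

**Step 4**
Reactants: 4 (−)-8-phenylmenthyl acetoacetate; 7 (2E,6E)-8-bromo-3,7-dimethylocta-2,6-dien-1-yl acetate
Product: 9 (−)-8-phenylmenthyl (6E,10E)-12-acetoxy-6,10-dimethyl-3-oxododeca-6,10-dienoate, via acetoacetate dianion 8 (not isolated)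
Conditions: NaH, THF, 0 °C; n-BuLi, 0 °C; then 7, −78 → −20 °C; 1 M HCl
Reagents that add atoms: none
Why: Dianion γ-alkylation of an acetoacetate (Weiler type), in which the terminal carbanion is far more nucleophilic than the stabilised α-carbon and displaces the primary allylic bromide by SN2 at low temperature faster than it attacks the acetate, forming the C1–C2 bond with both E alkenes retained.

**Step 5**
Reactants: 9 (−)-8-phenylmenthyl (6E,10E)-12-acetoxy-6,10-dimethyl-3-oxododeca-6,10-dienoate
Product: 13 (−)-8-phenylmenthyl (1R,4aR,5R,8aR)-5-(acetoxymethyl)-4a-methyl-6-methylidene-2-oxodecahydronaphthalene-1-carboxylate (trans-decalin; C4–H epimerisable; drawn with the ester equatorial), via α-keto ester radical 10 (not isolated), via monocyclic C10 radical 11 (not isolated), via bicyclic C8 radical 12 (not isolated)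
Conditions: Mn(OAc)3·2H2O (2.2 equiv), Cu(OAc)2·H2O (1 equiv), Yb(OTf)3 (1 equiv), degassed CF3CH2OH, −5 → 0 °C
Reagents that add atoms: none
Why: Oxidative free-radical polyene cyclisation of the Mn(OAc)3/Cu(OAc)2 type, in which Mn(OAc)3 oxidises the Yb(OTf)3-chelated enol to an electrophilic α-radical so that the normally nucleophilic C4 bonds to the nucleophilic alkene carbon C5 (6-endo, ring A), the C10 radical then closes ring B at C9 through a chair–chair array whose E alkenes give the trans fusion and an equatorial C9 CH2OAc, the auxiliary phenyl ring stacked over one face of the syn-chelated dicarbonyl directs C5 to the Re face of C4 and thereby sets C5, C10 and C9 as drawn, and Cu(OAc)2 converts the tertiary C8 radical into the less substituted methylidene by oxidative elimination.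

**Step 6**
Reactants: 13 bicyclic β-keto ester
Product: 14 (−)-8-phenylmenthyl (1S,4aR,5R,8aS)-5-(acetoxymethyl)-1,4a-dimethyl-6-methylidene-2-oxodecahydronaphthalene-1-carboxylate (C4 methyl equatorial; ester axial and cis to the C10 methyl)
Conditions: K2CO3, MeI, acetone, 50 °C
Reagents that add atoms: iodomethane, CI
Why: C-alkylation of the cyclic β-keto ester enolate, in which iodomethane approaches C4 anti to the axial C10 methyl group (1,3-diaxial shielding of the other face) so that the new methyl ends up equatorial and the ester axial, which fixes the quaternary C4 centre.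

**Step 7**
Reactants: 14 C4-methylated keto ester
Product: 15 (1R,2R,4aR,5R,8aS)-1,5-bis(hydroxymethyl)-1,4a-dimethyl-6-methylidenedecahydronaphthalen-2-ol
Conditions: LiAlH4 (6 equiv), THF, −20 °C → reflux; then H2O, aq. NaOH
Reagents that add atoms: none
Why: LiAlH4 reduction, in which hydride attacks the C3 ketone along the axial trajectory on the face opposite the axial C4 ester and the C10 methyl to give the equatorial C3 alcohol cis to the C4 CH2OH, while the hindered ester and the acetate are reduced to the two primary alcohols with release of the recoverable auxiliary.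

**Step 8**
Reactants: 15 decalin triol; 16 umbelliferone (7-hydroxy-2H-chromen-2-one)
Product: 17 7-{[(1R,4aS,5R,6R,8aR)-6-hydroxy-5-(hydroxymethyl)-5,8a-dimethyl-2-methylidenedecahydronaphthalen-1-yl]methoxy}-2H-chromen-2-one
Conditions: PPh3, DIAD, THF, 0 → 40 °C
Reagents that add atoms: none
Why: Mitsunobu etherification, in which the acidic phenol (pKa about 7.8) displaces the oxyphosphonium of the C11 primary alcohol by SN2, whereas the neopentyl C4 CH2OH (1,3-diaxial to the C10 methyl) and the hindered secondary C3–OH are not displaced at a useful rate; no stereocentre is involved.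

**Step 9**
Reactants: 17 aryl ether diol
Product: 18 [(1R,2R,4aR,5R,8aS)-2-hydroxy-1,4a-dimethyl-6-methylidene-5-{[(2-oxo-2H-chromen-7-yl)oxy]methyl}decahydronaphthalen-1-yl]methyl acetate (CNP0271943.1)
Conditions: AcCl (1.1 equiv), 2,4,6-collidine, CH2Cl2, −40 → 0 °C
Reagents that add atoms: acetyl chloride, CC(Cl)=O
Why: Kinetically selective O-acylation at low temperature acetylates the primary C4 CH2OH faster than the equatorial secondary C3–OH flanked by the quaternary C4, giving the target without touching any stereocentre.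

**Compound list**
1 | (−)-8-phenylmenthol, (1R,2S,5R)-5-methyl-2-(2-phenylpropan-2-yl)cyclohexan-1-ol | O[C@@H]1C[C@H](C)CC[C@H]1C(C)(C)c1ccccc1 | starting material
2 | 2,2,6-trimethyl-4H-1,3-dioxin-4-one | CC1=CC(=O)OC(C)(C)O1 | starting material
3 | acetylketene (formed in situ) | CC(=O)C=C=O | intermediate
4 | (−)-8-phenylmenthyl acetoacetate | CC(=O)CC(=O)O[C@@H]1C[C@H](C)CC[C@H]1C(C)(C)c1ccccc1 | intermediate
5 | geranyl acetate | CC(C)=CCC/C(C)=C/COC(C)=O | starting material
6 | (2E,6E)-8-hydroxy-3,7-dimethylocta-2,6-dien-1-yl acetate | OC/C(C)=C/CC/C(C)=C/COC(C)=O | intermediate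
7 | (2E,6E)-8-bromo-3,7-dimethylocta-2,6-dien-1-yl acetate | BrC/C(C)=C/CC/C(C)=C/COC(C)=O | intermediate
8 | sodium lithium dianion (dienolate) of 4 (formed in situ) | [Na+].[Li+].C=C([O-])C=C([O-])O[C@@H]1C[C@H](C)CC[C@H]1C(C)(C)c1ccccc1 | intermediate
9 | (−)-8-phenylmenthyl (6E,10E)-12-acetoxy-6,10-dimethyl-3-oxododeca-6,10-dienoate | CC(=O)OC/C=C(\C)CC/C=C(\C)CCC(=O)CC(=O)O[C@@H]1C[C@H](C)CC[C@H]1C(C)(C)c1ccccc1 | intermediate
10 | C4 α-keto ester radical of 9 (formed in situ) | CC(=O)OC/C=C(\C)CC/C=C(\C)CCC(=O)[CH]C(=O)O[C@@H]1C[C@H](C)CC[C@H]1C(C)(C)c1ccccc1 | intermediate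
11 | monocyclic C10 tertiary radical; ring A closed (formed in situ) | CC(=O)OC/C=C(\C)CC[C@@H]1[C@@H](C(=O)O[C@@H]2C[C@H](C)CC[C@H]2C(C)(C)c2ccccc2)C(=O)CC[C]1C | intermediate
12 | bicyclic C8 tertiary radical; rings A and B closed (formed in situ) | C[C]1CC[C@@H]2[C@@H](C(=O)O[C@@H]3C[C@H](C)CC[C@H]3C(C)(C)c3ccccc3)C(=O)CC[C@@]2(C)[C@@H]1COC(C)=O | intermediate
13 | (−)-8-phenylmenthyl (1R,4aR,5R,8aR)-5-(acetoxymethyl)-4a-methyl-6-methylidene-2-oxodecahydronaphthalene-1-carboxylate | C=C1CC[C@@H]2[C@@H](C(=O)O[C@@H]3C[C@H](C)CC[C@H]3C(C)(C)c3ccccc3)C(=O)CC[C@@]2(C)[C@@H]1COC(C)=O | intermediate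
14 | (−)-8-phenylmenthyl (1S,4aR,5R,8aS)-5-(acetoxymethyl)-1,4a-dimethyl-6-methylidene-2-oxodecahydronaphthalene-1-carboxylate | C=C1CC[C@@H]2[C@](C)(C(=O)O[C@@H]3C[C@H](C)CC[C@H]3C(C)(C)c3ccccc3)C(=O)CC[C@@]2(C)[C@@H]1COC(C)=O | intermediate
15 | (1R,2R,4aR,5R,8aS)-1,5-bis(hydroxymethyl)-1,4a-dimethyl-6-methylidenedecahydronaphthalen-2-ol | C=C1CC[C@@H]2[C@](C)(CO)[C@H](O)CC[C@@]2(C)[C@@H]1CO | intermediate
16 | umbelliferone, 7-hydroxy-2H-chromen-2-one | O=c1ccc2ccc(O)cc2o1 | starting material
17 | 7-{[(1R,4aS,5R,6R,8aR)-6-hydroxy-5-(hydroxymethyl)-5,8a-dimethyl-2-methylidenedecahydronaphthalen-1-yl]methoxy}-2H-chromen-2-one | C=C1CC[C@@H]2[C@](C)(CO)[C@H](O)CC[C@@]2(C)[C@@H]1COc1ccc2ccc(=O)oc2c1 | intermediate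
18 | [(1R,2R,4aR,5R,8aS)-2-hydroxy-1,4a-dimethyl-6-methylidene-5-{[(2-oxo-2H-chromen-7-yl)oxy]methyl}decahydronaphthalen-1-yl]methyl acetate | C=C1CC[C@@H]2[C@](C)(COC(C)=O)[C@H](O)CC[C@@]2(C)[C@@H]1COc1ccc2ccc(=O)oc2c1 | target

**Totals**
Total step count: 9. Longest linear sequence: 8 steps (5 → 18, steps 2 to 9); step 1 is a one-step side branch.

**Steps most likely to fail**

The most fragile operation is step 5. Three things can go wrong:
- Product 13 is still an enolisable β-keto ester and can be oxidised again while Cu(OAc)2 is present. This is limited by using only 2.2 equiv of Mn(OAc)3 at −5 °C, and the trans-decalin has no β-hydrogen syn to C4 for an oxidative elimination.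
- Some endocyclic C7=C8 alkene can accompany the methylidene.
- The allylic acetate could ionise in CF3CH2OH.

The sense of induction rests on a stacking model for the chelated auxiliary and on analogy with arene-terminated cyclisations of such esters, not on a direct precedent for this substrate. The minor auxiliary diastereomer has to be removed by chromatography at 13 or 14, before the auxiliary is cleaved.

The fallback for step 5 sets out from 9. Chlorination at C2 with N-chlorosuccinimide and catalytic Mg(ClO4)2 in EtOAc gives the α-chloro keto ester F1. The same Mn(OAc)3/Cu(OAc)2/Yb(OTf)3 bicyclisation then gives the 4-chloro bicyclic keto ester F2, whose fully substituted C4 cannot be oxidised further. Zn dust in AcOH removes the chlorine, and the route is rejoined at 13.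

Step 8 may be slow because C11 is flanked by the quaternary C10, and the two other hydroxyl groups could interfere. The fallback sets out from 15:
- 2,2-dimethoxypropane and PPTS in acetone tie up the C3–OH and the C4 CH2OH as the acetonide alcohol F3.
- MsCl and Et3N convert the free C11–OH into the methanesulfonate F4.
- Umbelliferone 16 with Cs2CO3 in DMF at 80 °C displaces the mesylate to give the acetonide aryl ether F5.
- Aqueous AcOH at 40 °C removes the acetonide, and the route is rejoined at 17.

Step 9 depends on a rate difference between a neopentyl primary and a hindered secondary alcohol, so over-acetylation or C3 acetylation is possible. The fallback sets out from 17. Bu2SnO in refluxing toluene with removal of water gives the dibutylstannylene acetal F6. This activates the primary oxygen, so that one equivalent of AcCl at 0 °C acylates only the CH2–O terminus, and the route is rejoined at 18.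

**Further compounds**
F1 | step 5 | (−)-8-phenylmenthyl (6E,10E)-12-acetoxy-2-chloro-6,10-dimethyl-3-oxododeca-6,10-dienoate (both C2 epimers) | CC(=O)OC/C=C(\C)CC/C=C(\C)CCC(=O)C(Cl)C(=O)O[C@@H]1C[C@H](C)CC[C@H]1C(C)(C)c1ccccc1
F2 | step 5 | 4-chloro analogue of 13 (trans-decalin as in 13; chlorine axial at C4; ester equatorial) | C=C1CC[C@@H]2[C@](C(=O)O[C@@H]3C[C@H](C)CC[C@H]3C(C)(C)c3ccccc3)(Cl)C(=O)CC[C@@]2(C)[C@@H]1COC(C)=O
F3 | step 8 | acetonide of 15 across the C3–OH and the C4 CH2OH (C11–OH free) | C=C1CC[C@@H]2[C@](C)(CO3)[C@H](OC3(C)C)CC[C@@]2(C)[C@@H]1CO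
F4 | step 8 | C11 methanesulfonate of F3 | C=C1CC[C@@H]2[C@](C)(CO3)[C@H](OC3(C)C)CC[C@@]2(C)[C@@H]1COS(C)(=O)=O
F5 | step 8 | acetonide of 17 | C=C1CC[C@@H]2[C@](C)(CO3)[C@H](OC3(C)C)CC[C@@]2(C)[C@@H]1COc1ccc2ccc(=O)oc2c1
F6 | step 9 | dibutylstannylene acetal of 17 (C3–O and C4 CH2–O bridged by SnBu2) | C=C1CC[C@@H]2[C@](C)(CO3)[C@H](O[Sn]3(CCCC)CCCC)CC[C@@]2(C)[C@@H]1COc1ccc2ccc(=O)oc2c1
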